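Everything rests on cutting C2–C6 of the cyclopentane and C7–C8 of the cyclohexane together, which opens the hydrindane to an acyclic (E,E)-trienone. One Lewis-acid-promoted intramolecular Diels–Alder reaction closes both rings and sets C2, C6 and C7. It exploits the trans fusion across C2–C6, the C7 carbon branch trans to C5, and C1, whose methylene and neighbouring C9 oxygen can both be drawn from a C1=C9 ring alkene carrying a C1 methyl. The precursor has the diene C8=C9–C1(CH3)=C2, the tether C3–C5 with its two oxygens and the acetoxyethyl branch, and the enone C6=C7–acetyl; its C3 oxygen is deliberately epimeric and is inverted after ring closure.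

Key step: step 15

Remark (numbering and faces): C1 carries C10 (methyl in 23–27, methylene from 28 on); C2 and C6 are the fusion carbons; C3 and C4 carry the ring oxygens; C5 carries C11 (CH(OAc)CH3); C7 carries C13 (acetyl carbon, later the epoxide carbon); C8 is the ring CH2; C9 carries the enoate; α is the face of H2, β the face of H6 and of the C7 side chain.

Remark (correction to the precursor): the C10 methyl is cis to C3 on the diene, so 1,3-allylic strain keeps H3, not the C3 oxygen, in the diene plane and the oxygen ends trans to C1; the cycloaddition is therefore run on the C3 epimer (C3 silyl ether, C4 isobutyrate, C11 acetate), and C3 is inverted afterwards by the Mitsunobu reaction that installs its isobutyrate.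

Remark (consequence and assumption): this design needs (S)-glyceraldehyde acetonide, for which the allylboration is the matched (Felkin) case; this aldehyde, the three Wittig ylides, the iodomethylboronate and (S)-2-acetoxypropanoyl chloride are taken as purchasable.

Step 1
Reactants: 1 (S)-but-3-yn-2-ol
Product: 2 (S)-tert-butyl(but-3-yn-2-yloxy)dimethylsilane
Conditions: TBSCl, imidazole, DMF, 0 °C → rt
Reagents that add atoms: tert-butyldimethylsilyl chloride, CC(C)(C)[Si](C)(C)Cl
Why: Silyl ether formation masks the hydroxyl for the organolithium step and leaves C11 untouched.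

Step 2
Reactants: 2 silyl ether of butynol; 3 2-(iodomethyl)-4,4,5,5-tetramethyl-1,3,2-dioxaborolane
Product: 5 (S)-propargylic pinacol boronate, via lithium acetylide 4 (not isolated)
Conditions: n-BuLi, THF, −78 °C; then 3, −78 °C → rt
Reagents that add atoms: none
Why: Matteson-type homologation, in which the acetylide adds to boron and the alkynyl group shifts from boron to carbon with loss of iodide, places the CH2–B unit on the alkyne terminus without touching C11.

Step 3
Reactants: 5 propargylic boronate
Product: 6 (S,Z)-allylic pinacol boronate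
Conditions: H2 (1 atm), Pd/CaCO3 poisoned with Pb(OAc)2, quinoline, hexane, rt
Reagents that add atoms: none
Why: Syn semi-hydrogenation of the alkyne on the poisoned palladium surface (Lindlar reduction) should give the (Z)-alkene, and pinacol allylboronates keep their geometry at room temperature.

Step 4
Reactants: 6 (S,Z)-allylic boronate; 7 (S)-2,2-dimethyl-1,3-dioxolane-4-carbaldehyde
Product: 9 homoallylic alcohol (C3/C4 anti and C4/C5 syn), via pinacol borate ester 8 (not isolated)
Conditions: toluene (2 M), 4 Å molecular sieves, rt, 3 d; then aq. NaHCO3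
Reagents that add atoms: none
Why: Allylboration through a closed chair (Zimmerman–Traxler) transition state, in which the (Z)-boronate gives the C4/C5 syn pair, the aldehyde is attacked on its Felkin face (C3/C4 anti), and the reagent, with H11 eclipsing its alkene to avoid 1,3-allylic strain, reacts anti to its silyloxy group, so that both preferences should reinforce each other in setting C4 and C5.

Step 5
Reactants: 9 homoallylic alcohol
Product: 10 C4 isobutyrate
Conditions: (CH3)2CHCOCl, pyridine, DMAP (cat.), CH2Cl2, 0 °C → rt
Reagents that add atoms: isobutyryl chloride, CC(C)C(Cl)=O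
Why: DMAP-catalysed acylation of the only free hydroxyl (ester formation) puts the C4 isobutyrate of the target in place with retention.

Step 6
Reactants: 10 C4 isobutyrate
Product: 11 C11 alcohol
Conditions: HF·pyridine, pyridine, THF, 0 °C → rt
Reagents that add atoms: none
Why: Fluoride-mediated desilylation under buffered, mildly acidic conditions frees the C11 hydroxyl while the acetonide and the ester stay and the base-promoted acyl shift from O4 is avoided.

Step 7
Reactants: 11 C11 alcohol
Product: 12 C11 acetate
Conditions: Ac2O, pyridine, DMAP (cat.), CH2Cl2, 0 °C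
Reagents that add atoms: acetic anhydride, CC(=O)OC(C)=O
Why: DMAP-catalysed acetylation, which should outpace any acyl shift from the neighbouring ester, installs the acetate of the target at C11.

Step 8
Reactants: 12 C11 acetate
Product: 14 C6 aldehyde, via 1,2,4-trioxolane 13 (not isolated)
Conditions: O3, CH2Cl2, −78 °C; then PPh3, −78 °C → rt
Reagents that add atoms: ozone, O=[O+][O-]
Why: Ozonolysis (1,3-dipolar cycloaddition, rearrangement to the ozonide, then phosphine reduction) cleaves the only alkene to the C6 aldehyde under neutral conditions that should leave C5 and both β-acyloxy groups in place.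

Step 9
Reactants: 14 C6 aldehyde; 15 1-(triphenyl-λ5-phosphanylidene)propan-2-one
Product: 16 (E)-enone (acetonide)
Conditions: CH2Cl2, rt
Reagents that add atoms: none
Why: Wittig olefination with a ketone-stabilised ylide, which is only weakly basic and E-selective, should build the C6=C7 enone without epimerising C5 or eliminating a β-acyloxy group.

Step 10
Reactants: 16 (E)-enone
Product: 17 C2,C3-diol
Conditions: AcOH/H2O (4:1), rt
Reagents that add atoms: none
Why: Acid-catalysed hydrolysis of the terminal isopropylidene acetal frees the diol, while esters, enone and C5 are stable to dilute acetic acid.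

Step 11
Reactants: 17 diol
Product: 18 bis(triethylsilyl) ether
Conditions: Et3SiCl, imidazole, CH2Cl2, 0 °C → rt
Reagents that add atoms: chlorotriethylsilane, CC[Si](Cl)(CC)CC
Why: Silyl ether formation at both hydroxyls with the chloride and imidazole, conditions that do not enolise the methyl ketone.

Step 12
Reactants: 18 bis(triethylsilyl) ether
Product: 20 C2 aldehyde with C3 triethylsilyl ether, via alkoxysulfonium chloride 19 (not isolated)
Conditions: (COCl)2, DMSO, CH2Cl2, −78 → −30 °C; then Et3N, −78 → 0 °C
Reagents that add atoms: none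
Why: Swern oxidation applied to a silyl ether, in which chlorodimethylsulfonium chloride cleaves the less hindered primary triethylsilyl ether to the alkoxysulfonium ion and the amine converts this into the aldehyde, while the secondary C3 silyl ether is kept.

Step 13
Reactants: 20 C2 aldehyde; 21 2-(triphenyl-λ5-phosphanylidene)propanal
Product: 22 (E)-2-methyl enal
Conditions: toluene, 80 °C
Reagents that add atoms: none
Why: Wittig olefination with a formyl-stabilised ylide gives the (E)-enal (C3 trans to the formyl group) under neutral conditions in which the α-silyloxy centre C3 should not epimerise and the enone does not react.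

Step 14
Reactants: 22 (E)-enal
Product: 23 (E,E)-trienone, the cycloaddition precursor
Conditions: Ph3PCH3+ Br−, KN(SiMe3)2, THF, −78 °C; then 22 (1 equiv of ylide), −78 → −20 °C
Reagents that add atoms: methyltriphenylphosphonium bromide, C[P+](c1ccccc1)(c1ccccc1)c1ccccc1.[Br-]
Why: Wittig methylenation at low temperature, where the ylide takes the aldehyde far faster than the conjugated methyl ketone or the esters, turns the enal into the terminal diene and leaves the C1=C2 geometry unchanged.

Step 15
Reactants: 23 (E,E)-trienone
Product: 24 trans-hydrindene with C7 acetyl (C3 α-silyl ether)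
Conditions: Me2AlCl (2.5 equiv), CH2Cl2, −78 → −20 °C; then aq. NaHCO3
Reagents that add atoms: none
Why: Me2AlCl binds the ketone oxygen and lowers the enone LUMO, so that the diene C2=C1–C9=C8 and the dienophile C6=C7 combine in one concerted, suprafacial [4+2] event, a Lewis-acid-promoted intramolecular Diels–Alder reaction of a 1,3,8-nonatriene with a terminal (E)-acyl dienophile, which is a known way to trans-hydrindenes. The cyclopentane closes through C2–C6 with the tether C3–C5 bridging the two termini, and the cyclohexene closes through C7–C8, which leaves the C1=C9 alkene with the methyl on C1. C6 and C7 follow from the (E)-geometry of the enone (acetyl trans to C5), and the endo transition state, with the complexed acetyl under the diene, ties C2 to them and gives the trans fusion. The absolute sense comes from the tether: 1,3-allylic strain with the C10 methyl holds H3 in the diene plane and turns the C3 silyl ether outward, while H5 eclipses C6=C7 and the acetoxyethyl group sits outside, so one face of each π system is selected in the same transition state. The step needs endo over exo selectivity and this pairing of faces; the Lewis acid should provide the first, and the C3 and C5 centres, acting in concert, the second.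

Step 16
Reactants: 24 cycloadduct
Product: 25 C3 α-alcohol
Conditions: HF·pyridine, pyridine, THF, 0 °C
Reagents that add atoms: none
Why: Fluoride-mediated desilylation of the triethylsilyl ether under mildly acidic conditions leaves the esters in place and avoids the base-promoted shift of the C4 isobutyryl group to the new cis hydroxyl.

Step 17
Reactants: 25 C3 α-alcohol
Product: 26 C3β,C4α-bis(isobutyrate)
Conditions: (CH3)2CHCO2H, PPh3, DIAD, toluene, 0 °C → rt
Reagents that add atoms: isobutyric acid, CC(C)C(=O)O
Why: Mitsunobu esterification activates the C3 hydroxyl as its alkoxyphosphonium ion and isobutyrate displaces it with inversion (SN2), which turns the α oxygen into the β isobutyrate cis to C1, the cis C4 ester being unable to take part from the rear.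

Step 18
Reactants: 26 bis(isobutyrate)
Product: 27 C1,C9 α-epoxide
Conditions: mCPBA, NaHCO3, CH2Cl2, 0 °C
Reagents that add atoms: 3-chloroperoxybenzoic acid, OOC(=O)c1cccc(Cl)c1
Why: Prilezhaev epoxidation of the trisubstituted alkene, faster than Baeyer–Villiger attack on the ketone, should occur on the α face, anti to the C3 isobutyrate that covers the β face next to C1, and so sets C1 and C9.

Step 19
Reactants: 27 α-epoxide
Product: 28 allylic alcohol (C1=C10 methylene, C9 α-hydroxyl)
Conditions: Cp2TiCl2 (2.5 equiv), Mn dust, THF, rt; then cold 0.5 M HCl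
Reagents that add atoms: none
Why: Cp2TiCl (trivalent titanium) opens the epoxide homolytically at the tertiary C1–O bond, and the C1 radical loses a hydrogen atom from the unhindered C10 methyl to a second Cp2TiCl, a known epoxide-to-allylic-alcohol isomerization that gives the exocyclic alkene and leaves the C9–O bond and its configuration untouched.

Step 20
Reactants: 28 allylic alcohol
Product: 29 epoxy alcohol with the (R)-2-methyloxiran-2-yl group at C7
Conditions: Me3S+ I−, KN(SiMe3)2 (3 equiv each), THF, −20 → 0 °C
Reagents that add atoms: trimethylsulfonium iodide, C[S+](C)C.[I-]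
Why: Corey–Chaykovsky methylene transfer, in which the ylide adds to the acetyl carbonyl anti to C6, the larger C7 substituent (Felkin–Anh), and the betaine closes to the epoxide, should set C13 as R, the esters reacting far more slowly with this ylide at low temperature.

Step 21
Reactants: 30 (S)-2-acetoxypropanoyl chloride
Product: 31 (S)-3-oxobutan-2-yl acetate
Conditions: MeMgBr, Fe(acac)3 (3 mol %), THF, −78 °C
Reagents that add atoms: methylmagnesium bromide, C[Mg]Br
Why: Iron-catalysed cross-coupling of the acid chloride with the methyl Grignard reagent (ketone synthesis by acyl substitution) stops at the ketone at −78 °C and should spare the acetate and the α stereocentre.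

Step 22
Reactants: 31 (S)-3-oxobutan-2-yl acetate; 32 tert-butyl 2-(triphenyl-λ5-phosphanylidene)acetate
Product: 33 tert-butyl (S,E)-4-acetoxy-3-methylpent-2-enoate
Conditions: toluene, 90 °C
Reagents that add atoms: none
Why: Wittig olefination of the activated α-acyloxy ketone with an ester-stabilised ylide should place the ester trans to the branched carbon, giving the (E)-enoate under neutral conditions that do not racemise the α centre.

Step 23
Reactants: 33 tert-butyl ester
Product: 34 (S,E)-4-acetoxy-3-methylpent-2-enoic acid
Conditions: CF3CO2H, CH2Cl2, 0 °C → rt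
Reagents that add atoms: none
Why: Acidolysis of the tert-butyl ester (E1 loss of isobutene) frees the acid without touching the secondary acetate or the alkene geometry.

Step 24
Reactants: 29 epoxy alcohol; 34 side-chain acid
Product: 36 CNP0131236.1, via mixed anhydride 35 (not isolated)
Conditions: 34, 2,4,6-Cl3C6H2COCl, Et3N, toluene, rt; then 29, DMAP, toluene, rt
Reagents that add atoms: none
Why: Yamaguchi esterification converts the acid into its mixed anhydride, and DMAP-catalysed acyl transfer to the C9 hydroxyl forms the ester with retention at C9 under conditions that keep the epoxide and the enoate geometry.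

Compound list

1 | (S)-but-3-yn-2-ol | C#C[C@H](C)O | starting material
2 | (S)-tert-butyl(but-3-yn-2-yloxy)dimethylsilane | C#C[C@H](C)O[Si](C)(C)C(C)(C)C | intermediate
3 | 2-(iodomethyl)-4,4,5,5-tetramethyl-1,3,2-dioxaborolane | ICB1OC(C)(C)C(C)(C)O1 | starting material
4 | lithium (S)-3-[(tert-butyldimethylsilyl)oxy]but-1-yn-1-ide | [Li]C#C[C@H](C)O[Si](C)(C)C(C)(C)C | intermediate (not isolated)
5 | (S)-tert-butyldimethyl{[5-(4,4,5,5-tetramethyl-1,3,2-dioxaborolan-2-yl)pent-3-yn-2-yl]oxy}silane | CC1(C)OB(CC#C[C@H](C)O[Si](C)(C)C(C)(C)C)OC1(C)C | intermediate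
6 | (S,Z)-tert-butyldimethyl{[5-(4,4,5,5-tetramethyl-1,3,2-dioxaborolan-2-yl)pent-3-en-2-yl]oxy}silane | CC1(C)OB(C/C=C\[C@H](C)O[Si](C)(C)C(C)(C)C)OC1(C)C | intermediate
7 | (S)-2,2-dimethyl-1,3-dioxolane-4-carbaldehyde | O=C[C@@H]1COC(C)(C)O1 | starting material
8 | pinacol borate ester of alcohol 9 (boron on the C4 oxygen) | CC1(C)OC[C@H](O1)[C@H](OB2OC(C)(C)C(C)(C)O2)[C@@H]([C@H](C)O[Si](C)(C)C(C)(C)C)C=C | intermediate (not isolated)
9 | (1R,2S)-1-[(4S)-2,2-dimethyl-1,3-dioxolan-4-yl]-2-[(1S)-1-[(tert-butyldimethylsilyl)oxy]ethyl]but-3-en-1-ol | CC1(C)OC[C@H](O1)[C@H](O)[C@@H]([C@H](C)O[Si](C)(C)C(C)(C)C)C=C | intermediate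
10 | C4 isobutyrate of 9 | CC1(C)OC[C@H](O1)[C@H](OC(=O)C(C)C)[C@@H]([C@H](C)O[Si](C)(C)C(C)(C)C)C=C | intermediate
11 | C11 alcohol (C4 isobutyrate, acetonide, vinyl) | CC1(C)OC[C@H](O1)[C@H](OC(=O)C(C)C)[C@@H]([C@H](C)O)C=C | intermediate
12 | C11 acetate (C4 isobutyrate, acetonide, vinyl) | CC1(C)OC[C@H](O1)[C@H](OC(=O)C(C)C)[C@@H]([C@H](C)OC(C)=O)C=C | intermediate
13 | 1,2,4-trioxolane (ozonide) of 12 | CC1(C)OC[C@H](O1)[C@H](OC(=O)C(C)C)[C@@H]([C@H](C)OC(C)=O)C1OCOO1 | intermediate (not isolated)
14 | C6 aldehyde (C4 isobutyrate, C11 acetate, acetonide) | CC1(C)OC[C@H](O1)[C@H](OC(=O)C(C)C)[C@@H]([C@H](C)OC(C)=O)C=O | intermediate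
15 | 1-(triphenyl-λ5-phosphanylidene)propan-2-one | CC(=O)C=P(c1ccccc1)(c1ccccc1)c1ccccc1 | starting material
16 | (E)-enone C6=C7–C(O)CH3 (acetonide, C4 isobutyrate, C11 acetate) | CC1(C)OC[C@H](O1)[C@H](OC(=O)C(C)C)[C@@H]([C@H](C)OC(C)=O)/C=C/C(C)=O | intermediate
17 | C2,C3-diol of the (E)-enone | OC[C@H](O)[C@H](OC(=O)C(C)C)[C@@H]([C@H](C)OC(C)=O)/C=C/C(C)=O | intermediate
18 | C2,C3-bis(triethylsilyl) ether of 17 | CC[Si](CC)(CC)OC[C@H](O[Si](CC)(CC)CC)[C@H](OC(=O)C(C)C)[C@@H]([C@H](C)OC(C)=O)/C=C/C(C)=O | intermediate
19 | dimethyl(alkoxy)sulfonium chloride at the C2 oxygen | C[S+](C)OC[C@H](O[Si](CC)(CC)CC)[C@H](OC(=O)C(C)C)[C@@H]([C@H](C)OC(C)=O)/C=C/C(C)=O.[Cl-] | intermediate (not isolated)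
20 | C2 aldehyde with C3 triethylsilyl ether | O=C[C@H](O[Si](CC)(CC)CC)[C@H](OC(=O)C(C)C)[C@@H]([C@H](C)OC(C)=O)/C=C/C(C)=O | intermediate
21 | 2-(triphenyl-λ5-phosphanylidene)propanal | CC(C=O)=P(c1ccccc1)(c1ccccc1)c1ccccc1 | starting material
22 | (E)-enal C2=C1(CH3)–C9HO with the (E)-enone | O=C/C(C)=C/[C@H](O[Si](CC)(CC)CC)[C@H](OC(=O)C(C)C)[C@@H]([C@H](C)OC(C)=O)/C=C/C(C)=O | intermediate
23 | (E,E)-trienone precursor (C3 triethylsilyl ether with C3 and C4 oxygens anti, C4 isobutyrate, C11 acetate) | C=C/C(C)=C/[C@H](O[Si](CC)(CC)CC)[C@H](OC(=O)C(C)C)[C@@H]([C@H](C)OC(C)=O)/C=C/C(C)=O | intermediate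
24 | trans-hydrindene cycloadduct (C1 methyl, C1=C9, C7 β-acetyl, C3 α-OSiEt3, C4 α-isobutyrate, C5 β-acetoxyethyl) | CC=1[C@H]2[C@H](O[Si](CC)(CC)CC)[C@H](OC(=O)C(C)C)[C@@H]([C@H](C)OC(C)=O)[C@@H]2[C@@H](C(C)=O)CC=1 | intermediate
25 | C3 α-alcohol of the cycloadduct | CC=1[C@H]2[C@H](O)[C@H](OC(=O)C(C)C)[C@@H]([C@H](C)OC(C)=O)[C@@H]2[C@@H](C(C)=O)CC=1 | intermediate
26 | C3β,C4α-bis(isobutyrate) with C7 acetyl | CC=1[C@H]2[C@@H](OC(=O)C(C)C)[C@H](OC(=O)C(C)C)[C@@H]([C@H](C)OC(C)=O)[C@@H]2[C@@H](C(C)=O)CC=1 | intermediate
27 | C1,C9 α-epoxide of 26 | C[C@]12O[C@H]1C[C@H](C(C)=O)[C@H]1[C@H]([C@H](C)OC(C)=O)[C@@H](OC(=O)C(C)C)[C@H](OC(=O)C(C)C)[C@@H]12 | intermediate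
28 | allylic alcohol (C1=C10 methylene, C9 α-OH, C7 acetyl) | C=C1[C@H]2[C@@H](OC(=O)C(C)C)[C@H](OC(=O)C(C)C)[C@@H]([C@H](C)OC(C)=O)[C@@H]2[C@@H](C(C)=O)C[C@@H]1O | intermediate
29 | epoxy alcohol (C7 (R)-2-methyloxiran-2-yl, C9 α-OH) | C=C1[C@H]2[C@@H](OC(=O)C(C)C)[C@H](OC(=O)C(C)C)[C@@H]([C@H](C)OC(C)=O)[C@@H]2[C@@H]([C@]2(C)CO2)C[C@@H]1O | intermediate
30 | (S)-2-acetoxypropanoyl chloride | ClC(=O)[C@H](C)OC(C)=O | starting material
31 | (S)-3-oxobutan-2-yl acetate | CC(=O)[C@H](C)OC(C)=O | intermediate
32 | tert-butyl 2-(triphenyl-λ5-phosphanylidene)acetate | CC(C)(C)OC(=O)C=P(c1ccccc1)(c1ccccc1)c1ccccc1 | starting material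
33 | tert-butyl (S,E)-4-acetoxy-3-methylpent-2-enoate | CC(C)(C)OC(=O)/C=C(\C)[C@H](C)OC(C)=O | intermediate
34 | (S,E)-4-acetoxy-3-methylpent-2-enoic acid | OC(=O)/C=C(\C)[C@H](C)OC(C)=O | intermediate
35 | mixed anhydride of 34 with 2,4,6-trichlorobenzoic acid | O=C(OC(=O)/C=C(\C)[C@H](C)OC(C)=O)c1c(Cl)cc(Cl)cc1Cl | intermediate (not isolated)
36 | CNP0131236.1 | C=C1[C@H]2[C@@H](OC(=O)C(C)C)[C@H](OC(=O)C(C)C)[C@@H]([C@H](C)OC(C)=O)[C@@H]2[C@@H]([C@]2(C)CO2)C[C@@H]1OC(=O)/C=C(\C)[C@H](C)OC(C)=O | target

Total step count: 24.
Longest linear sequence: 21 steps (steps 1–20 and 24, from 1).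

Steps most likely to fail

Step 15. The Lewis acid may cleave or ionize the dienylic C3 silyl ether, or the endo preference may erode if the reaction has to be warmed, so that cis-fused material forms. The fallback sets out from 23 and returns at 25. The silyl ether is removed first with HF·pyridine to give the dienol F1, and F1 is cyclized without any Lewis acid by heating in toluene (110 °C, with BHT). 1,3-Allylic strain still fixes the diene face and a free hydroxyl cannot ionize under neutral conditions. The trans-fused adduct, separated from any cis-fused isomer, is alcohol 25 itself, so step 16 is skipped.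

Step 17. Substitution at the ring carbinol may be slow, leaving unreacted alcohol or giving elimination towards C4. The fallback sets out from 25 and returns at 26. The alcohol is converted with Tf2O and pyridine (CH2Cl2, −20 °C) into the triflate F2, which is displaced with inversion by caesium isobutyrate and 18-crown-6 in toluene at room temperature. This is a stepwise sulfonate displacement instead of the redox condensation.

Step 20. Methylene transfer to the acetyl carbonyl may show poor facial selectivity, giving both C13 epimers. The fallback sets out from 28 and returns at 29. Lithiated (S)-N,S-dimethyl-S-phenylsulfoximine (n-BuLi, THF, −78 °C, excess to allow for the free hydroxyl) adds to the ketone. The β-hydroxysulfoximine F3 with the required C13 configuration is separated by chromatography, and the other epimer is returned to 28 by thermolysis, which reverses the addition. N-Methylation with Me3O+ BF4− gives the aminosulfoxonium salt F4, and KOt-Bu in THF at −20 °C closes the epoxide to 29 with loss of the sulfinamide.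

Further compounds
F1 | step 15 | (E,E)-trienone with free C3 hydroxyl (dienol) | C=C/C(C)=C/[C@H](O)[C@H](OC(=O)C(C)C)[C@@H]([C@H](C)OC(C)=O)/C=C/C(C)=O
F2 | step 17 | C3 α-triflate of 25 | CC=1[C@H]2[C@H](OS(=O)(=O)C(F)(F)F)[C@H](OC(=O)C(C)C)[C@@H]([C@H](C)OC(C)=O)[C@@H]2[C@@H](C(C)=O)CC=1
F3 | step 20 | β-hydroxysulfoximine adduct of 28 (C13 tertiary alcohol, CH2–S(O)(=NCH3)Ph) | C=C1[C@H]2[C@@H](OC(=O)C(C)C)[C@H](OC(=O)C(C)C)[C@@H]([C@H](C)OC(C)=O)[C@@H]2[C@@H]([C@@](C)(O)C[S@@](=O)(=NC)c3ccccc3)C[C@@H]1O
F4 | step 20 | (dimethylamino)sulfoxonium tetrafluoroborate from F3 | C=C1[C@H]2[C@@H](OC(=O)C(C)C)[C@H](OC(=O)C(C)C)[C@@H]([C@H](C)OC(C)=O)[C@@H]2[C@@H]([C@@](C)(O)C[S@@+](=O)(N(C)C)c3ccccc3)C[C@@H]1O.F[B-](F)(F)F
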